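**Plan**

- Retrosynthesis: remove the O7–S bond and the benzyl cap on O3'. Open ring C at O1–C2 to a β-amino enone. Rejoin its N and O as the N–O bond of an isoxazole. Cut that isoxazole at C2–C3 and C4–O (flavone numbering) into a ring B nitrile oxide and a ring A aryl alkyne.
- Enabling feature: C2–C3–C4 of ring C is a three-carbon unit oxidised at both ends (C4 ketone, C2 at the acyl level), i.e. a masked 1,3-dicarbonyl. It sits between ring B on C2 and a ring A whose 2,4,6-oxygen pattern is symmetric.
- Forward order: ring A alkyne (2 steps) and ring B hydroximoyl chloride (2 steps) are joined as the isoxazole. The N–O bond is then cleaved, acid closes ring C, O7 is sulfated and O3' is debenzylated.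
- Stereochemistry: the target has no stereocentre. Regiochemistry is fixed by the 3,5-selective cycloaddition, by the symmetry of ring A, and by the 3'-benzyl ether together with the chelated 5-OH, which leave O7 as the only site for sulfation.

Key step: step 5

Assumption: the sulfate is carried as its sodium salt and converted into the free hydrogen sulfate, as the target is drawn, only in the last operation; the free acid should be kept cold because aryl hydrogen sulfates hydrolyse under their own acidity.

**Route**

Step 1
Reactants: 1 2,4,6-trihydroxybenzaldehyde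
Product: 2 2,4,6-tris(methoxymethoxy)benzaldehyde
Conditions: NaH (3.6 equiv), MOMCl (3.6 equiv), DMF, 0 °C→rt
Reagents that add atoms: chloromethyl methyl ether, COCCl
Why: Williamson-type O-alkylation of the sodium phenoxides by the reactive α-chloro ether; full deprotonation with NaH breaks the hydrogen bonds from the ortho hydroxyls to the aldehyde so that all three oxygens are capped, and the non-enolisable aldehyde is untouched.

Step 2
Reactants: 2 2,4,6-tris(methoxymethoxy)benzaldehyde
Product: 3 2-ethynyl-1,3,5-tris(methoxymethoxy)benzene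
Conditions: dimethyl (1-diazo-2-oxopropyl)phosphonate, K2CO3, MeOH, rt
Reagents that add atoms: dimethyl (1-diazo-2-oxopropyl)phosphonate (Ohira–Bestmann reagent), CC(=O)C(=[N+]=[N-])P(=O)(OC)OC
Why: Ohira–Bestmann (Seyferth–Gilbert) homologation, in which methoxide deacetylates the reagent, the diazomethylphosphonate anion adds to the aldehyde and loses dimethyl phosphate and then N2, and the alkylidene carbene rearranges to the terminal alkyne under mild base that the MOM acetals tolerate.

Step 3
Reactants: 4 3-benzyloxy-4-methoxybenzaldehyde (O-benzylisovanillin, commercial)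
Product: 5 (E)-3-benzyloxy-4-methoxybenzaldehyde oxime
Conditions: NH2OH·HCl, NaOAc, EtOH/H2O, rt
Reagents that add atoms: hydroxylamine hydrochloride, Cl.NO
Why: acetate-buffered condensation of an aryl aldehyde with hydroxylamine (oxime formation), which gives the E aldoxime.

Step 4
Reactants: 5 (E)-3-benzyloxy-4-methoxybenzaldehyde oxime
Product: 6 (Z)-3-benzyloxy-N-hydroxy-4-methoxybenzimidoyl chloride
Conditions: NCS (1.05 equiv), DMF, 0 °C→rt
Reagents that add atoms: N-chlorosuccinimide, O=C1CCC(=O)N1Cl
Why: electrophilic chlorination of the aldoxime carbon with NCS in DMF is the standard hydroximoyl chloride synthesis and, with one equivalent at or below rt, should outpace chlorination of the dialkoxyarene ring.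

Step 5
Reactants: 3 2-ethynyl-1,3,5-tris(methoxymethoxy)benzene; 6 (Z)-3-benzyloxy-N-hydroxy-4-methoxybenzimidoyl chloride
Product: 8 3-(3-benzyloxy-4-methoxyphenyl)-5-[2,4,6-tris(methoxymethoxy)phenyl]isoxazole, via 3-benzyloxy-4-methoxybenzonitrile oxide 7 (not isolated)
Conditions: KHCO3 (3 equiv), EtOAc, rt→40 °C; 6 (1.5 equiv) added in portions
Reagents that add atoms: none
Why: Solid KHCO3 slowly dehydrochlorinates 6 to nitrile oxide 7, which adds across the terminal alkyne of 3 in a concerted, asynchronous thermal (3+2) cycloaddition (Huisgen 1,3-dipolar cycloaddition of a nitrile oxide to an alkyne, the standard entry to 3,5-diarylisoxazoles). The dipole carbon bonds to the unsubstituted alkyne carbon (the future C2–C3 bond of the flavone) and the dipole oxygen to the aryl-bearing carbon (the future C4–O bond), so both bonds of the five-membered ring form in the same step and the aromatic isoxazole results without an oxidation. The ring is closed by the intermolecular cycloaddition itself, not by a separate cyclisation, and no stereocentre is created. The selectivity needed is regiochemical (3,5- over 3,4-disubstitution) and is secured by the terminal alkyne, whose hydrogen-bearing carbon is the only terminus the aryl-substituted dipole carbon can reach, an orientation reinforced by the two ortho MOM ethers that shield the internal carbon. Dimerisation of 7 to the furoxan is the competing pathway and is held back by generating the dipole slowly from a heterogeneous base in the presence of the alkyne and by using 6 in excess.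

Step 6
Reactants: 8 3-(3-benzyloxy-4-methoxyphenyl)-5-[2,4,6-tris(methoxymethoxy)phenyl]isoxazole
Product: 9 (Z)-3-amino-3-(3-benzyloxy-4-methoxyphenyl)-1-[2,4,6-tris(methoxymethoxy)phenyl]prop-2-en-1-one
Conditions: Mo(CO)6 (1 equiv), MeCN/H2O, 80 °C
Reagents that add atoms: none
Why: reductive isoxazole ring opening, in which molybdenum hexacarbonyl binds the ring nitrogen and delivers two electrons into the weak N–O bond while water supplies the hydrogens, gives the Z β-amino enone held by an N–H···O=C hydrogen bond under neutral conditions that spare the MOM acetals and the benzyl ether.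

Step 7
Reactants: 9 (Z)-3-amino-3-(3-benzyloxy-4-methoxyphenyl)-1-[2,4,6-tris(methoxymethoxy)phenyl]prop-2-en-1-one
Product: 11 2-(3-benzyloxy-4-methoxyphenyl)-5,7-dihydroxy-4H-chromen-4-one (3'-O-benzyldiosmetin), via tris-phenol enaminone 10 (not isolated)
Conditions: 3 M HCl in MeOH, 60 °C
Reagents that add atoms: none
Why: acid transacetalisation removes the three MOM groups and protonates the vinylogous amide, an ortho phenol then adds to C2 (6-endo-trig addition–elimination on the enaminone, or 6-exo-trig on its iminium tautomer) and ammonia is expelled to give the 4-pyranone; both ortho hydroxyls of the symmetric ring A lead to the same flavone, any diketone formed by hydrolysis cyclodehydrates to the same product, and the benzyl and methyl ethers are acid-stable.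

Step 8
Reactants: 11 2-(3-benzyloxy-4-methoxyphenyl)-5,7-dihydroxy-4H-chromen-4-one
Product: 13 sodium 2-(3-benzyloxy-4-methoxyphenyl)-5-hydroxy-4-oxo-4H-chromen-7-yl sulfate, via pyridinium sulfate salt 12 (not isolated)
Conditions: SO3·pyridine (3 equiv), pyridine, rt; then aq. NaHCO3, C18 chromatography
Reagents that add atoms: sulfur trioxide–pyridine complex, [O-]S(=O)(=O)[n+]1ccccc1; sodium hydrogen carbonate, [Na+].OC(=O)[O-]
Why: O-sulfonation of a phenol by the SO3·pyridine complex should occur only at the acidic 7-OH, because O3' is benzylated and the 5-OH is locked in a hydrogen bond to the C4 carbonyl, and bicarbonate work-up gives the stable sodium salt.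

Step 9
Reactants: 13 sodium 2-(3-benzyloxy-4-methoxyphenyl)-5-hydroxy-4-oxo-4H-chromen-7-yl sulfate
Product: 15 luteolin 4'-methyl ether 7-sulfate (5-hydroxy-2-(3-hydroxy-4-methoxyphenyl)-4-oxo-4H-chromen-7-yl hydrogen sulfate), via sodium diosmetin 7-sulfate 14 (not isolated)
Conditions: H2 (1 atm), 10% Pd/C, MeOH/H2O, rt; then aq. HCl (1 equiv), 0 °C, C18 desalting
Reagents that add atoms: none
Why: hydrogenolysis of the benzyl aryl ether over Pd/C at ambient pressure should leave the sulfate monoester anion, the aryl methyl ether and the chromone C2–C3 double bond intact, and one equivalent of strong acid then protonates the sulfate before desalting.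

**Compound list**

1 | 2,4,6-trihydroxybenzaldehyde | O=Cc1c(O)cc(O)cc1O | starting material
2 | 2,4,6-tris(methoxymethoxy)benzaldehyde | O=Cc1c(OCOC)cc(OCOC)cc1OCOC | intermediate
3 | 2-ethynyl-1,3,5-tris(methoxymethoxy)benzene | C#Cc1c(OCOC)cc(OCOC)cc1OCOC | intermediate
4 | 3-benzyloxy-4-methoxybenzaldehyde | COc1ccc(C=O)cc1OCc1ccccc1 | starting material
5 | (E)-3-benzyloxy-4-methoxybenzaldehyde oxime | COc1ccc(/C=N/O)cc1OCc1ccccc1 | intermediate
6 | (Z)-3-benzyloxy-N-hydroxy-4-methoxybenzimidoyl chloride | COc1ccc(/C(Cl)=N/O)cc1OCc1ccccc1 | intermediate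
7 | 3-benzyloxy-4-methoxybenzonitrile oxide | COc1ccc(C#[N+][O-])cc1OCc1ccccc1 | intermediate (not isolated)
8 | 3-(3-benzyloxy-4-methoxyphenyl)-5-[2,4,6-tris(methoxymethoxy)phenyl]isoxazole | COc1ccc(-c2cc(-c3c(OCOC)cc(OCOC)cc3OCOC)on2)cc1OCc1ccccc1 | intermediate
9 | (Z)-3-amino-3-(3-benzyloxy-4-methoxyphenyl)-1-[2,4,6-tris(methoxymethoxy)phenyl]prop-2-en-1-one | COc1ccc(/C(N)=C/C(=O)c2c(OCOC)cc(OCOC)cc2OCOC)cc1OCc1ccccc1 | intermediate
10 | (Z)-3-amino-3-(3-benzyloxy-4-methoxyphenyl)-1-(2,4,6-trihydroxyphenyl)prop-2-en-1-one | COc1ccc(/C(N)=C/C(=O)c2c(O)cc(O)cc2O)cc1OCc1ccccc1 | intermediate (not isolated)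
11 | 2-(3-benzyloxy-4-methoxyphenyl)-5,7-dihydroxy-4H-chromen-4-one (3'-O-benzyldiosmetin) | COc1ccc(-c2cc(=O)c3c(O)cc(O)cc3o2)cc1OCc1ccccc1 | intermediate
12 | pyridinium 2-(3-benzyloxy-4-methoxyphenyl)-5-hydroxy-4-oxo-4H-chromen-7-yl sulfate | COc1ccc(-c2cc(=O)c3c(O)cc(OS(=O)(=O)[O-])cc3o2)cc1OCc1ccccc1.c1cc[nH+]cc1 | intermediate (not isolated)
13 | sodium 2-(3-benzyloxy-4-methoxyphenyl)-5-hydroxy-4-oxo-4H-chromen-7-yl sulfate | COc1ccc(-c2cc(=O)c3c(O)cc(OS(=O)(=O)[O-])cc3o2)cc1OCc1ccccc1.[Na+] | intermediate
14 | sodium 5-hydroxy-2-(3-hydroxy-4-methoxyphenyl)-4-oxo-4H-chromen-7-yl sulfate | COc1ccc(-c2cc(=O)c3c(O)cc(OS(=O)(=O)[O-])cc3o2)cc1O.[Na+] | intermediate (not isolated)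
15 | luteolin 4'-methyl ether 7-sulfate (5-hydroxy-2-(3-hydroxy-4-methoxyphenyl)-4-oxo-4H-chromen-7-yl hydrogen sulfate) | COc1ccc(-c2cc(=O)c3c(O)cc(OS(=O)(=O)O)cc3o2)cc1O | target

**Step count**

Total steps: 9. Longest linear sequence: 7 steps (from 1 through steps 1, 2, 5, 6, 7, 8, 9; equally from 4 through steps 3, 4, 5, 6, 7, 8, 9).

**Steps most likely to fail**

1. Step 5. The hindered, electron-rich alkyne may react so slowly that the nitrile oxide dimerises faster than it is trapped. The fallback reaches the same enaminone without a dipole and sets out from 4 and 2. Aldehyde 4 is homologated with the Ohira–Bestmann reagent (K2CO3, MeOH) to 2-(benzyloxy)-4-ethynyl-1-methoxybenzene F1. Its lithium acetylide (n-BuLi, THF, −78 °C) is added to aldehyde 2 to give racemic 3-(3-benzyloxy-4-methoxyphenyl)-1-[2,4,6-tris(methoxymethoxy)phenyl]prop-2-yn-1-ol F2. MnO2 in CH2Cl2 oxidises this to 3-(3-benzyloxy-4-methoxyphenyl)-1-[2,4,6-tris(methoxymethoxy)phenyl]prop-2-yn-1-one F3. Conjugate addition of ammonia (NH3 in MeOH, sealed tube) to the ynone places nitrogen on the ring B carbon and returns to the route at 9.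

2. Step 9. Hydrogenation may run on to saturate the C2–C3 double bond, or the sulfate ester may be solvolysed during hydrogenolysis and acidification. The fallback removes the benzyl group before any sulfate is present and relies on acidity for site selectivity. It sets out from 11, which is debenzylated with BCl3 and pentamethylbenzene (cation scavenger) in CH2Cl2 at −78 °C to diosmetin F4. Treatment with SO3·NMe3 and one equivalent of Na2CO3 in aqueous dioxane should sulfate only the 7-phenoxide, the most acidic hydroxyl. The 3'-OH is less acidic and flanked by the methoxy group, and the 5-OH is chelated. This gives the sodium salt directly and comes back to the route at 14, which is acidified as in step 9.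

3. Step 8. Sulfation may stall or overrun, and the polar salt may be lost or partly hydrolysed during purification. The fallback installs the sulfate as a neutral, chromatographable diester and sets out from 11. 2,2,2-Trichloroethyl chlorosulfate with Et3N and DMAP in THF should give 2-(3-benzyloxy-4-methoxyphenyl)-5-hydroxy-4-oxo-4H-chromen-7-yl 2,2,2-trichloroethyl sulfate F5, purified on silica. Zn dust and HCO2NH4 in MeOH then cleave the trichloroethyl group by reductive fragmentation to ammonium 2-(3-benzyloxy-4-methoxyphenyl)-5-hydroxy-4-oxo-4H-chromen-7-yl sulfate F6. Evaporation from aqueous NaHCO3 exchanges the cation and returns to the route at 13.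

**Further compounds**

F1 | step 5 | 2-(benzyloxy)-4-ethynyl-1-methoxybenzene | C#Cc1ccc(OC)c(OCc2ccccc2)c1
F2 | step 5 | 3-(3-benzyloxy-4-methoxyphenyl)-1-[2,4,6-tris(methoxymethoxy)phenyl]prop-2-yn-1-ol (racemic) | COCOc1cc(OCOC)c(C(O)C#Cc2ccc(OC)c(OCc3ccccc3)c2)c(OCOC)c1
F3 | step 5 | 3-(3-benzyloxy-4-methoxyphenyl)-1-[2,4,6-tris(methoxymethoxy)phenyl]prop-2-yn-1-one | COCOc1cc(OCOC)c(C(=O)C#Cc2ccc(OC)c(OCc3ccccc3)c2)c(OCOC)c1
F4 | step 9 | diosmetin (5,7-dihydroxy-2-(3-hydroxy-4-methoxyphenyl)-4H-chromen-4-one) | COc1ccc(-c2cc(=O)c3c(O)cc(O)cc3o2)cc1O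
F5 | step 8 | 2-(3-benzyloxy-4-methoxyphenyl)-5-hydroxy-4-oxo-4H-chromen-7-yl 2,2,2-trichloroethyl sulfate | COc1ccc(-c2cc(=O)c3c(O)cc(OS(=O)(=O)OCC(Cl)(Cl)Cl)cc3o2)cc1OCc1ccccc1
F6 | step 8 | ammonium 2-(3-benzyloxy-4-methoxyphenyl)-5-hydroxy-4-oxo-4H-chromen-7-yl sulfate | COc1ccc(-c2cc(=O)c3c(O)cc(OS(=O)(=O)[O-])cc3o2)cc1OCc1ccccc1.[NH4+]
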